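Saturday's run showed two peaks and left substrate and reagent to be found by difference.

| flask | substrate | reagent | remark | time |
|---|---|---|---|---|
| Saturday's | 0.070 M | 0.060 M | run made earlier |  |
| Thursday's | 0.11 M | 0.060 M | run made earlier |  |
| flask | 0.050 M | 0.0600 M |  | 15 d |

| run | time / d | target / % | isomer of the product / % |
|---|---|---|---|
| Saturday's | 0.625 | 34 | 20 |
| Saturday's | 1.67 | 21 | 42 |
| Saturday's | 4.00 | 5 | 66 |
| Saturday's | 10.0 | 0 | 82 |
| Thursday's | 0.625 | 27 | 18 |
| Thursday's | 1.67 | 15 | 35 |
| Thursday's | 4.00 | 4 | 49 |
| Thursday's | 10.0 | 1 | 53 |

(each reading ± 1.5 percentage points)



- ratio of target to isomer of the product at 15 min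
- ratio of target to isomer of the product at 15 d
- which of target and isomer of the product there is more of at 15 d

At 10.0 d, Thursday's target and isomer together stood at 54.0% against the 54.5% its reagent allowed, so I took one reagent per substrate. Target fell while isomer rose, so I read target as formed reversibly from substrate and reagent. At 0.625 d, Saturday's [reagent] by difference was 0.0222 M, more than Thursday's 0.0105 M, so I used Saturday's reading. Taking binding as equilibrated by then, it gave a reading of the dissociation constant, [substrate][reagent]/[target], of 0.0300 M, counting as substrate whatever target and isomer did not hold.

In this flask substrate is the limiting reagent, so for 15 d I took [reagent] as the excess, 0.0100 M. My two amounts are that excess and that constant. Their ratio is the binding number, 0.333, the target held per unbound substrate at the excess. I expected isomer to lead at 15 d, as Saturday's run ended at 82% isomer and 0% target. The binding number gives no early ratio.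

The forecast gave 170 at 15 min and 0.004 at 15 d, with isomer of the product ahead, calling the late ratio “poorly constrained”. The flask gave 61.7 and 0.00304, with isomer of the product ahead.

    reagent + other conformer → isomer of the product (k = 0.110 M⁻¹ min⁻¹)
    reagent → decomposition product (k = 6.50 × 10⁻⁷ min⁻¹)
    substrate ⇌ other conformer (K = 0.390, k = 8.10 × 10⁻⁴ min⁻¹)
    substrate + reagent ⇌ target (K = 32.0 M⁻¹, k = 0.0400 M⁻¹ min⁻¹)

Substrate's forward binding half-life at the charged amounts, 0.20 d, is shorter than the 0.59 d of its forward passage into other conformer. At 15.0 d, this flask held 0.306 target per substrate and other conformer together, against my binding number of 0.333.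

In the neighbour flask with 0.24 M of reagent, the excess of 0.190 M gives a binding number of 6.33. That neighbour ended with 6.31 target per substrate and other conformer together, with 10.1% target and a target-to-isomer ratio of 0.115.

All runs come from a simulation from invented constants, noise included.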